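**Retrosynthetic overview**
1. C3'–C7 bond (last step): chiral phosphoric acid-catalysed 1,6-Friedel–Crafts arylation of the chalcone helichrysetin 12 onto the vinylogous para-quinone methide 13, formed in the flask from diol 9; this sets C7.
2. C5=C6: E-selective cross-metathesis of homoallylic alcohol 4 with racemic allylic alcohol 8 (its carbinol centre is erased in line 1).
3. C3 stereocentre: chiral phosphoric acid-catalysed allylboration of 3-phenylpropanal 1 (first stereocentre, metal-free).
4. Chalcone enone: Claisen–Schmidt condensation of acetophenone 10 with 4-hydroxybenzaldehyde 5.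
5. No ring is formed: all four benzene rings are bought intact; the order is chain, chalcone, then coupling.

Assumption: compounds 1, 2, 5, 6, 10 and both enantiomers of the phosphoric acid TRIP are bought. Diarylheptanoid numbering is used for the chain (C1 bears phenyl, C3 the carbinol, C7 the 4-hydroxyphenyl group) and primed numbers for ring A of the chalcone. The target SMILES corresponds to (3S,7S).

**Step 1**
Reactants: 1 3-phenylpropanal; 2 allylboronic acid pinacol ester
Product: 4 (S)-1-phenylhex-5-en-3-ol, via pinacol borate ester 3 (not isolated)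
Conditions: (R)-3,3'-bis(2,4,6-triisopropylphenyl)-1,1'-binaphthyl-2,2'-diyl hydrogen phosphate [(R)-TRIP] (5 mol%), 2 (1.2 equiv), toluene, −30 °C, 24 h; then H2O work-up
Reagents that add atoms: allylboronic acid pinacol ester (compound 2), C=CCB1OC(C)(C)C(C)(C)O1
Why: Chiral phosphoric acid-catalysed allylboration, in which the acid hydrogen-bonds to a boronate oxygen and the formyl hydrogen and delivers the allyl group through a chair transition state to the Re face of the aldehyde, setting C3 as S (about 90% ee expected; the minor enantiomer ends as a separable diastereomer after step 5).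

**Step 2**
Reactants: 5 4-hydroxybenzaldehyde; 6 vinylmagnesium bromide
Product: 8 rac-1-(4-hydroxyphenyl)prop-2-en-1-ol, via bis(bromomagnesium) alkoxide phenoxide 7 (not isolated)
Conditions: CH2=CHMgBr (2.5 equiv), THF, 0 °C → rt; then H2O / aq NH4Cl, 0 °C
Reagents that add atoms: vinylmagnesium bromide (compound 6), C=C[Mg]Br
Why: Grignard 1,2-addition to the aldehyde after the first equivalent has deprotonated the phenol; the carbinol centre is racemic on purpose because it is erased in step 5.

**Step 3**
Reactants: 4 (S)-1-phenylhex-5-en-3-ol; 8 rac-1-(4-hydroxyphenyl)prop-2-en-1-ol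
Product: 9 (3S,5E,7RS)-7-(4-hydroxyphenyl)-1-phenylhept-5-ene-3,7-diol (about 1:1 at C7)
Conditions: second-generation Hoveyda–Grubbs catalyst RuCl2(H2IMes)(=CH-C6H4-2-OiPr) (5 mol%), 1,4-benzoquinone (10 mol%), 8 (3 equiv), CH2Cl2, 40 °C, 12 h; Et3N-deactivated silica
Reagents that add atoms: none
Why: Olefin cross-metathesis between a fast-reacting terminal homoallylic alcohol and a slowly dimerising secondary allylic alcohol used in excess gives the E cross product under thermodynamic control; free alcohols and phenols are tolerated, benzoquinone suppresses ruthenium hydride isomerisation of the allylic alcohol, and C3 is untouched.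

**Step 4**
Reactants: 10 1-(2,4-dihydroxy-6-methoxyphenyl)ethan-1-one; 5 4-hydroxybenzaldehyde
Product: 12 helichrysetin [(E)-1-(2,4-dihydroxy-6-methoxyphenyl)-3-(4-hydroxyphenyl)prop-2-en-1-one], via aldol adduct 11 (not isolated)
Conditions: KOH (50% aq, 15 equiv), EtOH, rt, 48 h, Ar; then 1 M HCl to pH 5, 0 °C
Reagents that add atoms: none
Why: Claisen–Schmidt aldol condensation, in which the methyl ketone enolate adds to the aldehyde and E1cB loss of water gives the E enone; excess KOH keeps all phenols as spectator phenoxides and cold acidification avoids flavanone closure.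

**Step 5**
Reactants: 9 (3S,5E,7RS)-7-(4-hydroxyphenyl)-1-phenylhept-5-ene-3,7-diol; 12 helichrysetin
Product: 14 calyxin H, via vinylogous para-quinone methide 13 (not isolated)
Conditions: (R)-3,3'-bis(2,4,6-triisopropylphenyl)-1,1'-binaphthyl-2,2'-diyl hydrogen phosphate [(R)-TRIP] (10 mol%), 12 (2 equiv), 5 Å molecular sieves, CH2Cl2/EtOAc 5:1, −20 °C, 9 added over 6 h; preparative HPLC
Reagents that add atoms: none
Why: Proposed new method: the phosphoric acid ionises both C7 epimers of 9 by loss of water to the same planar quinone methide 13 and then acts as a bifunctional template (P–OH to the quinone methide carbonyl, P=O to the free 4'-OH of 12, the 2'-OH being held by the ketone), so that C3' of ring A, the most electron-rich carbon (ortho to two OH, para to OMe), attacks the Si face of C7 inside the hydrogen-bonded ion pair and rearomatisation gives the 7S product with the E alkene left in place; attack at C7 (1,6) over C5 (1,8) is expected because C7 is the carbon held nearest to the bound nucleophile, and the remote C3 carbinol takes no part, so the catalyst alone sets C7; the closest known reaction type is the chiral phosphoric acid-catalysed enantioselective 1,6-addition of phenols, naphthols and indoles to para-quinone methides generated in situ from para-hydroxybenzyl alcohols, which has not been shown for a δ-alkenyl quinone methide from a secondary allylic alcohol or with an unprotected acylphloroglucinol chalcone as the carbon nucleophile.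

**Compound list**
1 | 3-phenylpropanal | O=CCCc1ccccc1 | starting material
2 | allylboronic acid pinacol ester | C=CCB1OC(C)(C)C(C)(C)O1 | starting material
3 | 4,4,5,5-tetramethyl-2-{[(3S)-1-phenylhex-5-en-3-yl]oxy}-1,3,2-dioxaborolane (pinacol borate ester of 4) | C=CC[C@@H](OB1OC(C)(C)C(C)(C)O1)CCc1ccccc1 | intermediate
4 | (S)-1-phenylhex-5-en-3-ol | C=CC[C@@H](O)CCc1ccccc1 | intermediate
5 | 4-hydroxybenzaldehyde | O=Cc1ccc(O)cc1 | starting material
6 | vinylmagnesium bromide | C=C[Mg]Br | starting material
7 | bis(bromomagnesium) alkoxide phenoxide of 8 | C=CC(O[Mg]Br)c1ccc(O[Mg]Br)cc1 | intermediate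
8 | rac-1-(4-hydroxyphenyl)prop-2-en-1-ol | C=CC(O)c1ccc(O)cc1 | intermediate
9 | (3S,5E,7RS)-7-(4-hydroxyphenyl)-1-phenylhept-5-ene-3,7-diol | Oc1ccc(C(O)/C=C/C[C@@H](O)CCc2ccccc2)cc1 | intermediate
10 | 1-(2,4-dihydroxy-6-methoxyphenyl)ethan-1-one | COc1cc(O)cc(O)c1C(C)=O | starting material
11 | 1-(2,4-dihydroxy-6-methoxyphenyl)-3-hydroxy-3-(4-hydroxyphenyl)propan-1-one (racemic aldol adduct) | COc1cc(O)cc(O)c1C(=O)CC(O)c1ccc(O)cc1 | intermediate
12 | helichrysetin, (E)-1-(2,4-dihydroxy-6-methoxyphenyl)-3-(4-hydroxyphenyl)prop-2-en-1-one | COc1cc(O)cc(O)c1C(=O)/C=C/c1ccc(O)cc1 | intermediate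
13 | 4-[(2E,5S)-5-hydroxy-7-phenylhept-2-en-1-ylidene]cyclohexa-2,5-dien-1-one | O=C1C=CC(=C/C=C/C[C@@H](O)CCc2ccccc2)C=C1 | intermediate
14 | calyxin H, (E)-1-{2,4-dihydroxy-3-[(1S,2E,5S)-5-hydroxy-1-(4-hydroxyphenyl)-7-phenylhept-2-en-1-yl]-6-methoxyphenyl}-3-(4-hydroxyphenyl)prop-2-en-1-one | COc1cc(O)c([C@@H](/C=C/C[C@@H](O)CCc2ccccc2)c2ccc(O)cc2)c(O)c1C(=O)/C=C/c1ccc(O)cc1 | target

**Step count**
Total steps: 5. Longest linear sequence: 3 (steps 1, 3, 5).

**Three steps most likely to fail**

Step 5 (the proposed new step). The risks are attack at C5 instead of C7 (giving the conjugated styrene regioisomer), attack by C5' of ring A, low or opposite facial selectivity, and self-alkylation of 9. If only the sense of induction is wrong, (S)-TRIP is used in the same way; the 7-epimer is a diastereomer and can be separated. The fallback uses known chemistry and sets out from 8 and 12. An iridium-catalysed, enantioconvergent, branched-selective allylic Friedel–Crafts alkylation is run with [Ir(cod)Cl]2, a BINOL-derived phosphoramidite–alkene ligand (the enantiomer that gives the 1S product) and Zn(OTf)2 as promoter. The metal attacks at the substituted allyl terminus and so gives (E)-1-{2,4-dihydroxy-3-[(1S)-1-(4-hydroxyphenyl)prop-2-en-1-yl]-6-methoxyphenyl}-3-(4-hydroxyphenyl)prop-2-en-1-one F1. Cross-metathesis of F1 with 4 (3 equiv, RuCl2(H2IMes)(=CH-C6H4-2-OiPr), CH2Cl2, 40 °C) then comes back to the route at 14.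

Step 3. The risks are ruthenium hydride isomerisation of 8 to the ethyl ketone, ionisation of the para-hydroxybenzylic alcohols 8 and 9 on acidic supports, and homodimers. The fallback sets out from 4 and does not need 8. Cross-metathesis of 4 with crotonaldehyde (same ruthenium catalyst) gives (2E,5S)-5-hydroxy-7-phenylhept-2-enal F2. 1,2-Addition of [4-(tert-butyldimethylsilyloxy)phenyl]magnesium bromide (2.2 equiv, THF, −78 °C) gives (1RS,2E,5S)-1-{4-[(tert-butyldimethylsilyl)oxy]phenyl}-7-phenylhept-2-ene-1,5-diol F3. Desilylation with Bu4NF (THF, 0 °C) comes back to the route at 9.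

Step 4. The risks are a slow condensation of two phenoxide-deactivated partners, a low yield and flavanone formation. The fallback sets out from 10 and 5. MOMCl/iPr2NEt on 10 gives 1-[2-hydroxy-6-methoxy-4-(methoxymethoxy)phenyl]ethan-1-one F4, and MOMCl/K2CO3 on 5 gives 4-(methoxymethoxy)benzaldehyde F5. KOH/EtOH condensation of these gives (E)-1-[2-hydroxy-6-methoxy-4-(methoxymethoxy)phenyl]-3-[4-(methoxymethoxy)phenyl]prop-2-en-1-one F6. HCl/MeOH then removes both acetals and comes back to the route at 12.

**Further compounds**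
F1 | step 5 | (E)-1-{2,4-dihydroxy-3-[(1S)-1-(4-hydroxyphenyl)prop-2-en-1-yl]-6-methoxyphenyl}-3-(4-hydroxyphenyl)prop-2-en-1-one | COc1cc(O)c([C@@H](C=C)c2ccc(O)cc2)c(O)c1C(=O)/C=C/c1ccc(O)cc1
F2 | step 3 | (2E,5S)-5-hydroxy-7-phenylhept-2-enal | O=C/C=C/C[C@@H](O)CCc1ccccc1
F3 | step 3 | (1RS,2E,5S)-1-{4-[(tert-butyldimethylsilyl)oxy]phenyl}-7-phenylhept-2-ene-1,5-diol | CC(C)(C)[Si](C)(C)Oc1ccc(C(O)/C=C/C[C@@H](O)CCc2ccccc2)cc1
F4 | step 4 | 1-[2-hydroxy-6-methoxy-4-(methoxymethoxy)phenyl]ethan-1-one | COCOc1cc(O)c(C(C)=O)c(OC)c1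
F5 | step 4 | 4-(methoxymethoxy)benzaldehyde | COCOc1ccc(C=O)cc1
F6 | step 4 | (E)-1-[2-hydroxy-6-methoxy-4-(methoxymethoxy)phenyl]-3-[4-(methoxymethoxy)phenyl]prop-2-en-1-one | COCOc1ccc(/C=C/C(=O)c2c(O)cc(OCOC)cc2OC)cc1
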